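**Strategy.** The hexacosanoyl chain is cut between C3 and C4 (C1 = ester carbonyl). C3 lies β to C1, so the C1–C3 end maps onto the acceptor terminus of benzyl acrylate, while the unbranched C4–C26 chain is the tricosyl radical set free when tetracosanoic (lignoceric) acid loses its carboxyl carbon as CO2. One photocatalytic decarboxylative Giese addition therefore forms the C3–C4 bond, trades CO2 for a CH2CH2CO2Bn unit and gives the target directly, redox-neutrally, with the benzyl ester (phenyl ring untouched) already in place. The precursor looks unlike the C23 fragment it delivers: a free C24 fatty acid, one carbon longer at the reacting end.

Key step: step 1

Remark on the chemistry: commercial benzyl acrylate is assumed to be passed through basic alumina to remove its phenolic stabiliser before use. The target has no stereocentre, so no descriptor is needed.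

Step 1
Reactants: 1 tetracosanoic acid (lignoceric acid); 2 benzyl acrylate (benzyl prop-2-enoate)
Product: 3 benzyl hexacosanoate
Conditions: 1 (1.3 equiv), 2 (1.0 equiv), 9-mesitylacridine (10 mol %), Cu(MeCN)4BF4 (10 mol %), PhCF3/CH2Cl2 (0.05 M), 400 nm LED, 40–45 °C, Ar
Reagents that add atoms: none
Why: This is a direct photocatalytic decarboxylative Giese (radical conjugate) addition, a known acridine/copper dual-catalytic reaction type for unactivated primary alkanoic acids and acrylates: the acridine hydrogen-bonds the carboxyl group of 1 and, on 400 nm excitation, proton-coupled electron transfer within the complex should give an acridinyl radical and the acyloxy radical, which loses CO2 to the primary tricosyl radical. This nucleophilic radical should add to the unsubstituted β-CH2 terminus of the electron-poor alkene 2, forming the C3–C4 bond and an ester-stabilised radical at C2. Cu(I) is expected to trap that electrophilic radical as a copper enolate that is protonated at C2, while the acridinyl radical returns its electron and proton, so both cycles close, the process is redox-neutral and CO2 is the only by-product. No ring is closed and no stereocentre is formed. The step needs β-regioselectivity, secured by the polarity match and the stabilised adduct radical, and mono-addition rather than telomerisation, secured by fast copper capture of the adduct radical and by keeping 2 as the dilute, limiting component; the benzyl ester and its benzylic C–H bonds should be inert to the primary alkyl radical.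

**Compound list**

1 | tetracosanoic acid (lignoceric acid) | CCCCCCCCCCCCCCCCCCCCCCCC(=O)O | starting material
2 | benzyl acrylate (benzyl prop-2-enoate) | C=CC(=O)OCc1ccccc1 | starting material
3 | benzyl hexacosanoate | CCCCCCCCCCCCCCCCCCCCCCCCCC(=O)OCc1ccccc1 | target

**Total step count:** 1
**Longest linear sequence:** 1 step

**Steps most likely to fail.** The route has a single step, so only step 1 can be named.

Step 1 could fail in three ways:
- The waxy C24 acid may dissolve incompletely, which would starve the acridine–acid complex and stall the decarboxylation.
- The C2 adduct radical may add to further acrylate (telomerisation or photopolymerisation of 2) instead of being reduced.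
- The tricosyl radical may be reduced prematurely to the alkane before it meets the acceptor.

Fallback for step 1: this sets out from 1 and returns at 3, using a pre-activated acid and reductive rather than oxidative radical generation. Acid 1 would be condensed with N-hydroxyphthalimide (DIC, cat. DMAP, CH2Cl2/THF, rt) to the redox-active ester 1,3-dioxoisoindolin-2-yl tetracosanoate F1, which is freely soluble and carries no acidic proton. F1 would then undergo a reductive decarboxylative Giese addition to 2 (Ru(bpy)3(PF6)2 1 mol %, Hantzsch ester 1.5 equiv, i-Pr2NEt, CH2Cl2, blue LED, rt). Single-electron reduction of the phthalimide ester should fragment it to the same tricosyl radical, and the Hantzsch ester should deliver the hydrogen atom to the C2 adduct radical, giving 3.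

**Further compounds**

F1 | step 1 | 1,3-dioxoisoindolin-2-yl tetracosanoate (N-hydroxyphthalimide ester of 1) | CCCCCCCCCCCCCCCCCCCCCCCC(=O)ON1C(=O)c2ccccc2C1=O
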